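**Retrosynthetic overview**

1. Quinone 22 ⇐ (Ag2O) hydroquinone 21 ⇐ thermal ring expansion of the four-membered ring of 4-alkenyl-4-hydroxycyclobutenone 18 by its two alkenyl carbons (4π opening, then 6π closure).
2. 18 ⇐ 1,2-addition of alkenyllithium 17 (from bromodiene 13, which already carries the whole decaprenyl chain) to methyl semisquarate 16 (from dimethyl squarate 14); this one bond fixes the position of all four ring substituents.
3. 13 ⇐ Zr-catalysed carboalumination of alkyne 6 (from all-E solanesol 1 and silylpropyne 3), then Pd-catalysed coupling of alkenylalane 12 with dibromide 11 (from crotonaldehyde 7); this sets the tenth E alkene.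
4. Enabling feature: in the quinone ring, C1(=O)–C6(OMe)=C5(H)–C4(=O) is a contiguous four-carbon unit with oxygen at both ends, i.e. the skeleton of 3-methoxycyclobutene-1,2-dione; the remaining edge C2(decaprenyl)=C3(CH3) is an alkene whose C3 still carried one H, and the hydroxyl on the sp3 carbon of the strained ring steers its opening.
5. Ring order: four-membered ring (bought as squarate) → six-membered ring of the target (step 10); no other ring is formed.

Key step: step 10

Remark: all-E solanesol supplies nine of the ten isoprene units; "solanesyl" and "decaprenyl" mean the all-E nonaprenyl and decaprenyl groups (CH2 attached first); the geometry of the CH3CH= bond in 9–19 is immaterial because that carbon becomes the aromatic C–CH3, and 16 is assumed to be accessible from dimethyl squarate in the way established for higher alkyl semisquarates.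

**Step 1**
Reactants: 1 solanesol
Product: 2 solanesyl bromide (all-E 1-bromo-3,7,11,15,19,23,27,31,35-nonamethylhexatriaconta-2,6,10,14,18,22,26,30,34-nonaene)
Conditions: PBr3, pyridine (cat.), Et2O/hexane, −10 to 0 °C
Reagents that add atoms: phosphorus tribromide, BrP(Br)Br
Why: PBr3 bromination of a primary allylic alcohol by SN2 displacement of the phosphite leaving group should keep the 2E geometry and the allylic position at low temperature.

**Step 2**
Reactants: 2 solanesyl bromide; 3 1-(trimethylsilyl)propyne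
Product: 5 trimethyl(3-solanesylprop-1-yn-1-yl)silane, via 3-lithio-1-(trimethylsilyl)propyne 4 (not isolated)
Conditions: 3, n-BuLi, THF, −78 to −20 °C; then 2, −78 °C to rt
Reagents that add atoms: none
Why: Propargylic lithiation of the silyl-capped propyne and SN2 alkylation by the primary allylic bromide (propargylic alkylation), the silyl group steering attack to the propargylic rather than the allenic terminus.

**Step 3**
Reactants: 5 trimethyl(3-solanesylprop-1-yn-1-yl)silane
Product: 6 3-solanesylprop-1-yne (all-E 6,10,14,18,22,26,30,34,38-nonamethylnonatriaconta-5,9,13,17,21,25,29,33,37-nonaen-1-yne)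
Conditions: K2CO3 (cat.), MeOH/THF, rt
Reagents that add atoms: none
Why: Base-mediated methanolysis of the C(sp)–Si bond (protodesilylation) should free the terminal alkyne without touching the polyene.

**Step 4**
Reactants: 7 (E)-but-2-enal (crotonaldehyde)
Product: 9 (Z)-2-bromobut-2-enal, via 2,3-dibromobutanal 8 (not isolated)
Conditions: Br2, CH2Cl2, 0 °C; then Et3N, 0 °C to rt
Reagents that add atoms: bromine, BrBr
Why: Anti addition of Br2 followed by E1cB loss of HBr from the acidic alpha position (bromination–dehydrobromination) should give the alpha-bromo enal as the isomer with CH3 trans to CHO.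

**Step 5**
Reactants: 9 (Z)-2-bromobut-2-enal
Product: 10 (Z)-2-bromobut-2-en-1-ol
Conditions: NaBH4, CeCl3·7H2O, MeOH, 0 °C
Reagents that add atoms: none
Why: Luche 1,2-reduction delivers hydride only to the aldehyde carbonyl and leaves the bromoalkene intact.

**Step 6**
Reactants: 10 (Z)-2-bromobut-2-en-1-ol
Product: 11 (Z)-1,2-dibromobut-2-ene
Conditions: PBr3, Et2O, 0 °C
Reagents that add atoms: phosphorus tribromide, BrP(Br)Br
Why: PBr3 bromination of the primary allylic alcohol by SN2; any transposed secondary bromide is harmless because both isomers give the same π-allyl complex in step 7.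

**Step 7**
Reactants: 6 3-solanesylprop-1-yne; 11 (Z)-1,2-dibromobut-2-ene
Product: 13 (1Z)-1-bromo-1-decaprenylprop-1-ene (CH3CH=C(Br)–decaprenyl), via alkenylalane 12 (not isolated)
Conditions: Me3Al, Cp2ZrCl2 (cat.), CH2Cl2, 0 °C to rt; volatiles removed; then 11, Pd(PPh3)4 (cat.), THF, rt
Reagents that add atoms: trimethylaluminium, C[Al](C)C
Why: Negishi Zr-catalysed carboalumination adds CH3 and Al syn across the terminal alkyne with Al at the terminus, which sets the tenth trisubstituted alkene as E, and the alkenylalane then couples with the allylic bromide under zerovalent palladium catalysis (Negishi alkenyl–allyl coupling) with retention at the alkenyl carbon and bond formation at the unsubstituted CH2 terminus of the 2-bromo-π-allyl complex, allylic C–Br oxidative addition being far faster than vinylic.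

**Step 8**
Reactants: 14 dimethyl squarate (3,4-dimethoxycyclobut-3-ene-1,2-dione)
Product: 16 3-methoxycyclobut-3-ene-1,2-dione (methyl semisquarate), via 4-hydroxy-2,3-dimethoxycyclobut-2-en-1-one 15 (not isolated)
Conditions: LiAlH(OtBu)3, THF, −78 °C; then 12 M HCl, CH2Cl2, 0 °C to rt
Reagents that add atoms: water, O
Why: The bulky hydride adds once to a squarate carbonyl, and acid then ionises the carbinol, water adds to the methoxy-stabilised allyl cation and methanol is lost (1,2-addition followed by acid-mediated transposition, the reaction type used for dialkyl squarates).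

**Step 9**
Reactants: 13 (1Z)-1-bromo-1-decaprenylprop-1-ene; 16 3-methoxycyclobut-3-ene-1,2-dione
Product: 18 4-[(1Z)-1-decaprenylprop-1-en-1-yl]-4-hydroxy-3-methoxycyclobut-2-en-1-one (racemic), via alkenyllithium 17 (not isolated)
Conditions: 13, t-BuLi (2 equiv), THF/Et2O, −78 °C; then added to 16, THF, −78 °C; aq NH4Cl
Reagents that add atoms: none
Why: Br–Li exchange proceeds with retention at −78 °C and the alkenyllithium adds 1,2 to the ketone-like carbonyl of 16 (the one attached to the methoxy-bearing carbon, the other being a deactivated vinylogous ester carbonyl), which places the carbinol carbon next to C–OMe; the new stereocentre forms as a racemate and is erased in step 10.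

**Step 10**
Reactants: 18 4-[(1Z)-1-decaprenylprop-1-en-1-yl]-4-hydroxy-3-methoxycyclobut-2-en-1-one
Product: 21 2-decaprenyl-6-methoxy-3-methylbenzene-1,4-diol, via dienylketene 19 (not isolated), via cyclohexa-2,4-dienone 20 (not isolated)
Conditions: p-xylene (degassed, dilute), 138 °C, Ar
Reagents that add atoms: none
Why: This is a Moore rearrangement: thermal conrotatory 4π opening of the strained ring cleaves the bond between the carbonyl carbon and the carbinol carbon, and the outward rotation of the donor OH (torquoselectivity) turns the alkenyl group inward, cis to the ketene, giving (Z)-dienylketene 19. Disrotatory 6π electrocyclisation then joins the ketene carbon to the CH(CH3) terminus of the alkenyl group, so the six-membered ring is closed in a 6π-electrocyclic mode as dienone 20 (net growth of the ring from four to six atoms), and enolisation gives the aromatic hydroquinone 21. The closest known reaction type is the thermal ring expansion of 4-alkenyl-4-hydroxycyclobutenones to hydroquinones. No stereocentre survives: the carbinol centre of 18 and the CH(CH3) centre of 20 both become aromatic carbons, and the propenyl geometry is erased. The selectivity needed is the direction of ring opening (an inward OH would trap the ketene as a butenolide), secured by the hydroxyl donor, and the placement of the four substituents, which is fixed by the connectivity of 18; the neutral, metal-free and oxygen-free conditions should leave the ten chain alkenes untouched.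

**Step 11**
Reactants: 21 2-decaprenyl-6-methoxy-3-methylbenzene-1,4-diol
Product: 22 2-decaprenyl-6-methoxy-3-methyl-1,4-benzoquinone (= 2-methoxy-5-methyl-6-decaprenyl-1,4-benzoquinone, the target)
Conditions: Ag2O, MgSO4, Et2O, rt, dark
Reagents that add atoms: none
Why: Ag2O dehydrogenates the electron-rich hydroquinone to the para-quinone under neutral conditions (hydroquinone-to-quinone oxidation) without affecting the trisubstituted alkenes.

**Compound list**

1 | solanesol (all-E nonaprenol) | OC/C=C(\C)CC/C=C(\C)CC/C=C(\C)CC/C=C(\C)CC/C=C(\C)CC/C=C(\C)CC/C=C(\C)CC/C=C(\C)CCC=C(C)C | starting material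
2 | solanesyl bromide | BrC/C=C(\C)CC/C=C(\C)CC/C=C(\C)CC/C=C(\C)CC/C=C(\C)CC/C=C(\C)CC/C=C(\C)CC/C=C(\C)CCC=C(C)C | intermediate
3 | 1-(trimethylsilyl)propyne | CC#C[Si](C)(C)C | starting material
4 | 3-lithio-1-(trimethylsilyl)propyne | [Li]CC#C[Si](C)(C)C | intermediate
5 | trimethyl(3-solanesylprop-1-yn-1-yl)silane | C[Si](C)(C)C#CCC/C=C(\C)CC/C=C(\C)CC/C=C(\C)CC/C=C(\C)CC/C=C(\C)CC/C=C(\C)CC/C=C(\C)CC/C=C(\C)CCC=C(C)C | intermediate
6 | 3-solanesylprop-1-yne | C#CCC/C=C(\C)CC/C=C(\C)CC/C=C(\C)CC/C=C(\C)CC/C=C(\C)CC/C=C(\C)CC/C=C(\C)CC/C=C(\C)CCC=C(C)C | intermediate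
7 | (E)-but-2-enal (crotonaldehyde) | C/C=C/C=O | starting material
8 | 2,3-dibromobutanal (racemic anti adduct, one enantiomer drawn) | C[C@H](Br)[C@H](Br)C=O | intermediate
9 | (Z)-2-bromobut-2-enal | C/C=C(\Br)C=O | intermediate
10 | (Z)-2-bromobut-2-en-1-ol | C/C=C(\Br)CO | intermediate
11 | (Z)-1,2-dibromobut-2-ene | C/C=C(\Br)CBr | intermediate
12 | dimethyl[(1E)-2-methyl-3-solanesylprop-1-en-1-yl]alane | C[Al](C)/C=C(\C)CC/C=C(\C)CC/C=C(\C)CC/C=C(\C)CC/C=C(\C)CC/C=C(\C)CC/C=C(\C)CC/C=C(\C)CC/C=C(\C)CCC=C(C)C | intermediate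
13 | (1Z)-1-bromo-1-decaprenylprop-1-ene | C/C=C(\Br)C/C=C(\C)CC/C=C(\C)CC/C=C(\C)CC/C=C(\C)CC/C=C(\C)CC/C=C(\C)CC/C=C(\C)CC/C=C(\C)CC/C=C(\C)CCC=C(C)C | intermediate
14 | dimethyl squarate | COC1=C(OC)C(=O)C1=O | starting material
15 | 4-hydroxy-2,3-dimethoxycyclobut-2-en-1-one (racemic) | COC1=C(OC)C(=O)C1O | intermediate
16 | 3-methoxycyclobut-3-ene-1,2-dione | COC1=CC(=O)C1=O | intermediate
17 | 1-decaprenylprop-1-en-1-yllithium (Li in place of Br of 13, geometry retained) | C/C=C(\[Li])C/C=C(\C)CC/C=C(\C)CC/C=C(\C)CC/C=C(\C)CC/C=C(\C)CC/C=C(\C)CC/C=C(\C)CC/C=C(\C)CC/C=C(\C)CCC=C(C)C | intermediate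
18 | 4-[(1Z)-1-decaprenylprop-1-en-1-yl]-4-hydroxy-3-methoxycyclobut-2-en-1-one (racemic) | C/C=C(\C1(O)C(OC)=CC1=O)C/C=C(\C)CC/C=C(\C)CC/C=C(\C)CC/C=C(\C)CC/C=C(\C)CC/C=C(\C)CC/C=C(\C)CC/C=C(\C)CC/C=C(\C)CCC=C(C)C | intermediate
19 | (3Z,5Z)-5-decaprenyl-4-hydroxy-3-methoxyhepta-1,3,5-trien-1-one (dienylketene) | C/C=C(\C(O)=C(OC)/C=C=O)C/C=C(\C)CC/C=C(\C)CC/C=C(\C)CC/C=C(\C)CC/C=C(\C)CC/C=C(\C)CC/C=C(\C)CC/C=C(\C)CC/C=C(\C)CCC=C(C)C | intermediate
20 | 5-decaprenyl-4-hydroxy-3-methoxy-6-methylcyclohexa-2,4-dien-1-one (racemic) | CC1C(=O)C=C(OC)C(O)=C1C/C=C(\C)CC/C=C(\C)CC/C=C(\C)CC/C=C(\C)CC/C=C(\C)CC/C=C(\C)CC/C=C(\C)CC/C=C(\C)CC/C=C(\C)CCC=C(C)C | intermediate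
21 | 2-decaprenyl-6-methoxy-3-methylbenzene-1,4-diol | COc1cc(O)c(C)c(C/C=C(\C)CC/C=C(\C)CC/C=C(\C)CC/C=C(\C)CC/C=C(\C)CC/C=C(\C)CC/C=C(\C)CC/C=C(\C)CC/C=C(\C)CCC=C(C)C)c1O | intermediate
22 | 2-decaprenyl-6-methoxy-3-methyl-1,4-benzoquinone | COC1=CC(=O)C(C)=C(C/C=C(\C)CC/C=C(\C)CC/C=C(\C)CC/C=C(\C)CC/C=C(\C)CC/C=C(\C)CC/C=C(\C)CC/C=C(\C)CC/C=C(\C)CCC=C(C)C)C1=O | target

**Step count and risks**

Total steps: 11. Longest linear sequence: 7 steps (steps 1, 2, 3, 7, 9, 10, 11, from solanesol).

Steps most likely to fail: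

1. Step 7. Risk: in the π-allyl stage the new bond may form partly at the methyl-bearing terminus, and palladium may go on to insert into the vinylic C–Br bond of the product, so that a second alkenyl group is transferred. Fallback (sets out from 6, returns at 13): the carboalumination of 6 is run as before, but alane 12 is quenched with I2 to give the isolable (1E)-1-iodo-2-methyl-3-solanesylprop-1-ene F1. I–Li exchange (t-BuLi, −78 °C) and MgBr2·OEt2 then give the alkenylmagnesium bromide, which is coupled with 11 under Li2CuCl4 catalysis (THF, −30 °C, fast addition, conditions that favour substitution at the halogen-bearing carbon of primary allylic halides). Copper does not activate the vinylic bromide, so over-coupling is excluded and 13 is reached.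

2. Step 9. Risk: proton transfer from the doubly allylic CH2 to the alkenyllithium, or deprotonation or conjugate attack at the ring CH of 16, may compete with 1,2-addition. Fallback (sets out from 10, 16 and 12, returns at 22): the chain is attached last. Alcohol 10 is silylated (TBSCl, imidazole) to tert-butyl{[(2Z)-2-bromobut-2-en-1-yl]oxy}dimethylsilane F2. Br–Li exchange and addition to 16 give 4-[(2Z)-1-(tert-butyldimethylsilyloxy)but-2-en-2-yl]-4-hydroxy-3-methoxycyclobut-2-en-1-one F3. The same thermal ring expansion gives 2-[(tert-butyldimethylsilyloxy)methyl]-6-methoxy-3-methylbenzene-1,4-diol F4, and Ag2O gives 2-[(tert-butyldimethylsilyloxy)methyl]-6-methoxy-3-methyl-1,4-benzoquinone F5. Ph3PBr2 converts the silyl ether directly into 2-(bromomethyl)-6-methoxy-3-methyl-1,4-benzoquinone F6. Coupling of F6 with alkenylalane 12 (made from 6 as in step 7) under zerovalent nickel catalysis (NiCl2(PPh3)2 reduced with n-BuLi, THF), a coupling type known for halomethylquinones and polyprenyl alanes, gives 22.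

3. Step 10. Risk: ring opening with the hydroxyl turned inward (the ketene is then trapped as a butenolide), sluggish 6π closure of the dienylketene whose methyl points inward, or ring closure of the free phenol onto the neighbouring prenyl alkene during prolonged heating. Fallback (sets out from 18, returns at 21): 18 is silylated (TMSCl, Et3N, DMAP cat.) to 4-[(1Z)-1-decaprenylprop-1-en-1-yl]-3-methoxy-4-(trimethylsilyloxy)cyclobut-2-en-1-one F7. The siloxy group rotates outward more strongly, cannot add to the ketene, and ends up masking exactly the phenol oxygen that flanks the decaprenyl chain. Thermolysis (toluene, 110 °C) gives 3-decaprenyl-5-methoxy-2-methyl-4-(trimethylsilyloxy)phenol F8, which K2CO3/MeOH desilylates to 21 just before step 11.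

**Further compounds**

F1 | step 7 | (1E)-1-iodo-2-methyl-3-solanesylprop-1-ene | I/C=C(\C)CC/C=C(\C)CC/C=C(\C)CC/C=C(\C)CC/C=C(\C)CC/C=C(\C)CC/C=C(\C)CC/C=C(\C)CC/C=C(\C)CCC=C(C)C
F2 | step 9 | tert-butyl{[(2Z)-2-bromobut-2-en-1-yl]oxy}dimethylsilane | C/C=C(\Br)CO[Si](C)(C)C(C)(C)C
F3 | step 9 | 4-[(2Z)-1-(tert-butyldimethylsilyloxy)but-2-en-2-yl]-4-hydroxy-3-methoxycyclobut-2-en-1-one (racemic) | C/C=C(\C1(O)C(OC)=CC1=O)CO[Si](C)(C)C(C)(C)C
F4 | step 9 | 2-[(tert-butyldimethylsilyloxy)methyl]-6-methoxy-3-methylbenzene-1,4-diol | COc1cc(O)c(C)c(CO[Si](C)(C)C(C)(C)C)c1O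
F5 | step 9 | 2-[(tert-butyldimethylsilyloxy)methyl]-6-methoxy-3-methyl-1,4-benzoquinone | COC1=CC(=O)C(C)=C(CO[Si](C)(C)C(C)(C)C)C1=O
F6 | step 9 | 2-(bromomethyl)-6-methoxy-3-methyl-1,4-benzoquinone | COC1=CC(=O)C(C)=C(CBr)C1=O
F7 | step 10 | 4-[(1Z)-1-decaprenylprop-1-en-1-yl]-3-methoxy-4-(trimethylsilyloxy)cyclobut-2-en-1-one (racemic) | C/C=C(\C1(O[Si](C)(C)C)C(OC)=CC1=O)C/C=C(\C)CC/C=C(\C)CC/C=C(\C)CC/C=C(\C)CC/C=C(\C)CC/C=C(\C)CC/C=C(\C)CC/C=C(\C)CC/C=C(\C)CCC=C(C)C
F8 | step 10 | 3-decaprenyl-5-methoxy-2-methyl-4-(trimethylsilyloxy)phenol | COc1cc(O)c(C)c(C/C=C(\C)CC/C=C(\C)CC/C=C(\C)CC/C=C(\C)CC/C=C(\C)CC/C=C(\C)CC/C=C(\C)CC/C=C(\C)CC/C=C(\C)CCC=C(C)C)c1O[Si](C)(C)C
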